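**Assumption:** the SMILES is read as (5S,6R,7S,8S) on the tetrahydrochromone ring, i.e. 5-OH/6-OH trans, 6-OH/7-OH trans and 7-OH/8-OAr cis; the four numbered starting materials and all common reagents are bought.

## Retrosynthetic overview

1. The last bond is the C8–O aryl ether, made by a Mitsunobu reaction with inversion at C8 between 6-hydroxy-7-methoxy-2-(2-phenylethyl)chromone and an all-trans 8-hydroxy-tetrahydrochromone protected at O5, O6 and O7.
2. Aromatic chromone: the γ-pyrone is closed onto the preformed arene after an intermolecular Claisen condensation of a 2-hydroxyacetophenone with ethyl 3-phenylpropanoate.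
3. Tetrahydrochromone: the γ-pyrone is closed last, after an intermolecular aldol of a tetra-oxygenated cyclohexanone enolate with 5-phenylpent-2-ynal, oxidation and O-cyclization.
4. Cyclohexanone (carbocycle formed first): Ferrier carbocyclization of a D-glucose-derived hex-5-enopyranoside. Glucose C2, C3, C4 become C8, C7, C6; a hydroxyl-directed ketone reduction sets C5.
5. Ring order: pyrone of the phenol half; carbocycle, then its pyrone; the halves are joined at the end.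

## Route

Step 1
Reactants: 1 2-methoxybenzene-1,4-diol
Product: 2 1-(2,5-dihydroxy-4-methoxyphenyl)ethan-1-one
Conditions: AcOH (1.5 equiv), BF3·OEt2 (as solvent), 90 °C; then water
Reagents that add atoms: acetic acid, CC(=O)O
Why: Friedel–Crafts (Nencki-type) C-acylation goes to the only ring position that is ortho to a free OH, para to the OMe and not flanked by two substituents.

Step 2
Reactants: 2 1-(2,5-dihydroxy-4-methoxyphenyl)ethan-1-one
Product: 3 1-[5-(benzyloxy)-2-hydroxy-4-methoxyphenyl]ethan-1-one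
Conditions: BnBr (1.05 equiv), K2CO3 (1.1 equiv), acetone, reflux
Reagents that add atoms: benzyl bromide, BrCc1ccccc1
Why: Williamson etherification is selective because the 2-OH is hydrogen-bonded to the ketone and only the 5-OH is alkylated.

Step 3
Reactants: 3 1-[5-(benzyloxy)-2-hydroxy-4-methoxyphenyl]ethan-1-one; 4 ethyl 3-phenylpropanoate
Product: 5 1-[5-(benzyloxy)-2-hydroxy-4-methoxyphenyl]-5-phenylpentane-1,3-dione
Conditions: NaH (4 equiv), THF, reflux; then 1 M HCl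
Reagents that add atoms: none
Why: Intermolecular crossed Claisen condensation of the acetophenone enolate (as phenoxide/enolate dianion) with the ester, driven by deprotonation of the β-diketone, forms the C2–C3 bond of the future chromone.

Step 4
Reactants: 5 1-[5-(benzyloxy)-2-hydroxy-4-methoxyphenyl]-5-phenylpentane-1,3-dione
Product: 6 6-(benzyloxy)-7-methoxy-2-(2-phenylethyl)-4H-chromen-4-one
Conditions: conc. HCl (cat.), AcOH, 60 °C
Reagents that add atoms: none
Why: Acid-catalysed cyclodehydration (phenol OH adds to the enolized 1,3-diketone, water is lost) closes the γ-pyrone ring.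

Step 5
Reactants: 6 6-(benzyloxy)-7-methoxy-2-(2-phenylethyl)-4H-chromen-4-one
Product: 7 6-hydroxy-7-methoxy-2-(2-phenylethyl)-4H-chromen-4-one
Conditions: H2 (1 atm), Pd/C (10 wt %), EtOAc/MeOH, rt
Reagents that add atoms: none
Why: Hydrogenolysis of the aryl benzyl ether is fast under conditions that leave the chromone C=C and C=O untouched.

Step 6
Reactants: 8 (but-3-yn-1-yl)benzene
Product: 9 5-phenylpent-2-ynal
Conditions: n-BuLi (1.05 equiv), THF, −78 °C; DMF (2 equiv), −78 → 0 °C; poured into cold 10% aq. KH2PO4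
Reagents that add atoms: N,N-dimethylformamide, CN(C)C=O
Why: Formylation of the lithium acetylide with DMF (Bouveault-type), with a buffered reverse quench that releases the ynal without amine conjugate addition.

Step 7
Reactants: 10 methyl 4,6-O-[(R)-benzylidene]-α-D-glucopyranoside
Product: 11 methyl 4,6-O-[(R)-benzylidene]-2-O-(4-methoxybenzyl)-α-D-glucopyranoside
Conditions: NaH (1.05 equiv), PMBCl (1.05 equiv), Bu4NI (cat.), DMF, −20 → 0 °C; chromatography
Reagents that add atoms: 4-methoxybenzyl chloride, COc1ccc(CCl)cc1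
Why: Williamson etherification favours the more acidic 2-OH (next to the anomeric carbon, cis to the anomeric OMe); the minor 3-O and bis-ethers are separated.

Step 8
Reactants: 11 methyl 4,6-O-[(R)-benzylidene]-2-O-(4-methoxybenzyl)-α-D-glucopyranoside
Product: 12 methyl 2-O-(4-methoxybenzyl)-α-D-glucopyranoside
Conditions: AcOH/H2O (4:1), 60 °C
Reagents that add atoms: none
Why: Acid-catalysed acetal hydrolysis removes the benzylidene group while the PMB ether and the methyl glycoside survive.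

Step 9
Reactants: 12 methyl 2-O-(4-methoxybenzyl)-α-D-glucopyranoside
Product: 13 methyl 6-deoxy-6-iodo-2-O-(4-methoxybenzyl)-α-D-glucopyranoside
Conditions: I2 (1.3 equiv), PPh3 (1.4 equiv), imidazole (2.5 equiv), toluene, 70 °C
Reagents that add atoms: iodine, II
Why: Garegg–Samuelsson (Appel-type) iodination converts only the primary 6-OH, leaving the secondary 3- and 4-OH free.

Step 10
Reactants: 13 methyl 6-deoxy-6-iodo-2-O-(4-methoxybenzyl)-α-D-glucopyranoside
Product: 14 methyl 6-deoxy-6-iodo-3,4-bis-O-(methoxymethyl)-2-O-(4-methoxybenzyl)-α-D-glucopyranoside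
Conditions: MOMCl (4 equiv), i-Pr2NEt (6 equiv), Bu4NI (cat.), CH2Cl2, reflux
Reagents that add atoms: chloromethyl methyl ether, COCCl
Why: Acetal-forming O-alkylation (MOM protection) of both secondary alcohols under non-nucleophilic amine base leaves the primary iodide intact.

Step 11
Reactants: 14 methyl 6-deoxy-6-iodo-3,4-bis-O-(methoxymethyl)-2-O-(4-methoxybenzyl)-α-D-glucopyranoside
Product: 15 methyl 6-deoxy-3,4-bis-O-(methoxymethyl)-2-O-(4-methoxybenzyl)-α-D-xylo-hex-5-enopyranoside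
Conditions: DBU (3 equiv), DMF, 80 °C
Reagents that add atoms: none
Why: E2 dehydroiodination across C5–C6 gives the exocyclic enol ether needed for carbocyclization.

Step 12
Reactants: 15 methyl 6-deoxy-3,4-bis-O-(methoxymethyl)-2-O-(4-methoxybenzyl)-α-D-xylo-hex-5-enopyranoside
Product: 16 (2S,3R,4S,5S)-5-hydroxy-2,3-bis(methoxymethoxy)-4-[(4-methoxybenzyl)oxy]cyclohexan-1-one
Conditions: Hg(OCOCF3)2 (10 mol %), acetone/H2O (4:1), rt; minor 5-epimer removed by chromatography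
Reagents that add atoms: water, O
Why: Ferrier carbocyclization (oxymercuration of the enol ether, loss of methanol, intramolecular aldol) gives the β-hydroxy ketone with the new OH mainly axial, trans to the MOM ether two carbons away; this OH serves only as the handle for step 13.

Step 13
Reactants: 16 (2S,3R,4S,5S)-5-hydroxy-2,3-bis(methoxymethoxy)-4-[(4-methoxybenzyl)oxy]cyclohexan-1-one
Product: 17 (1S,3S,4R,5R,6S)-4,5-bis(methoxymethoxy)-6-[(4-methoxybenzyl)oxy]cyclohexane-1,3-diol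
Conditions: Me4NBH(OAc)3 (5 equiv), MeCN/AcOH (1:1), −25 °C
Reagents that add atoms: none
Why: Saksena–Evans hydroxyl-directed reduction: the axial OH binds boron and delivers hydride to the same face, so the new 3-OH is equatorial, 1,3-anti and trans to the adjacent OMOM; this carbon becomes C5 of the target.

Step 14
Reactants: 17 (1S,3S,4R,5R,6S)-4,5-bis(methoxymethoxy)-6-[(4-methoxybenzyl)oxy]cyclohexane-1,3-diol
Product: 18 (1S,2S,3R,4S,5S)-5-[(tert-butyldimethylsilyl)oxy]-3,4-bis(methoxymethoxy)-2-[(4-methoxybenzyl)oxy]cyclohexan-1-ol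
Conditions: TBSCl (1.1 equiv), imidazole (2.5 equiv), DMF, 0 °C
Reagents that add atoms: tert-butyldimethylsilyl chloride, CC(C)(C)[Si](C)(C)Cl
Why: Silyl ether formation is faster at the equatorial OH than at the axial OH, which is shielded by 1,3-diaxial hydrogens.

Step 15
Reactants: 18 (1S,2S,3R,4S,5S)-5-[(tert-butyldimethylsilyl)oxy]-3,4-bis(methoxymethoxy)-2-[(4-methoxybenzyl)oxy]cyclohexan-1-ol
Product: 19 (2R,3S,4S,5S)-5-[(tert-butyldimethylsilyl)oxy]-3,4-bis(methoxymethoxy)-2-[(4-methoxybenzyl)oxy]cyclohexan-1-one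
Conditions: DMP (1.3 equiv), CH2Cl2, rt
Reagents that add atoms: none
Why: Dess–Martin oxidation of the remaining axial alcohol is neutral, so the β-silyloxy group is not eliminated and the all-equatorial α-alkoxy centre is not epimerized.

Step 16
Reactants: 19 (2R,3S,4S,5S)-5-[(tert-butyldimethylsilyl)oxy]-3,4-bis(methoxymethoxy)-2-[(4-methoxybenzyl)oxy]cyclohexan-1-one; 9 5-phenylpent-2-ynal
Product: 20 (3S,4S,5S,6R)-3-[(tert-butyldimethylsilyl)oxy]-2-(1-hydroxy-5-phenylpent-2-yn-1-yl)-4,5-bis(methoxymethoxy)-6-[(4-methoxybenzyl)oxy]cyclohexan-1-one (mixture of epimers at C2 and the carbinol carbon)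
Conditions: LiN(i-Pr)2 (1.1 equiv), THF, −78 °C; then 9 (1.3 equiv), −78 °C; AcOH quench at −78 °C
Reagents that add atoms: none
Why: Kinetic deprotonation at the CH2 (away from the α-alkoxy carbon) and intermolecular aldol addition to the ynal form the C4a–C4 bond; the equatorial β-OTBS is poorly aligned for E1cB loss and both new centres are erased in step 17.

Step 17
Reactants: 20 (3S,4S,5S,6R)-3-[(tert-butyldimethylsilyl)oxy]-2-(1-hydroxy-5-phenylpent-2-yn-1-yl)-4,5-bis(methoxymethoxy)-6-[(4-methoxybenzyl)oxy]cyclohexan-1-one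
Product: 22 (5S,6S,7S,8R)-5-[(tert-butyldimethylsilyl)oxy]-6,7-bis(methoxymethoxy)-8-[(4-methoxybenzyl)oxy]-2-(2-phenylethyl)-5,6,7,8-tetrahydro-4H-chromen-4-one, via ynedione 21 (not isolated)
Conditions: DMP (1.3 equiv), CH2Cl2, 0 °C → rt; filtered and concentrated; then Et2NH (0.3 equiv), EtOH, rt
Reagents that add atoms: none
Why: Dess–Martin oxidation gives the enolized 2-alkynoyl ketone, and amine-catalysed conjugate addition followed by 6-exo addition–elimination of the enol oxygen (oxa-Michael-type cyclization) closes the γ-pyrone through the O1–C2 bond.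

Step 18
Reactants: 22 (5S,6S,7S,8R)-5-[(tert-butyldimethylsilyl)oxy]-6,7-bis(methoxymethoxy)-8-[(4-methoxybenzyl)oxy]-2-(2-phenylethyl)-5,6,7,8-tetrahydro-4H-chromen-4-one
Product: 23 (5S,6S,7R,8R)-5-[(tert-butyldimethylsilyl)oxy]-8-hydroxy-6,7-bis(methoxymethoxy)-2-(2-phenylethyl)-5,6,7,8-tetrahydro-4H-chromen-4-one
Conditions: DDQ (1.5 equiv), CH2Cl2/pH 7 buffer (10:1), 0 °C → rt
Reagents that add atoms: none
Why: Oxidative PMB cleavage by DDQ frees only the 8-OH, since MOM and TBS ethers and the pyrone are inert to it.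

Step 19
Reactants: 23 (5S,6S,7R,8R)-5-[(tert-butyldimethylsilyl)oxy]-8-hydroxy-6,7-bis(methoxymethoxy)-2-(2-phenylethyl)-5,6,7,8-tetrahydro-4H-chromen-4-one; 7 6-hydroxy-7-methoxy-2-(2-phenylethyl)-4H-chromen-4-one
Product: 24 (5S,6S,7S,8S)-5-[(tert-butyldimethylsilyl)oxy]-8-{[7-methoxy-4-oxo-2-(2-phenylethyl)-4H-chromen-6-yl]oxy}-6,7-bis(methoxymethoxy)-2-(2-phenylethyl)-5,6,7,8-tetrahydro-4H-chromen-4-one
Conditions: PPh3 (2 equiv), DIAD (2 equiv), toluene/THF, 0 °C → rt
Reagents that add atoms: none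
Why: Mitsunobu etherification: the phenoxide displaces the C8 oxyphosphonium by SN2 at a position activated like a vinylogous α-hydroxy carbonyl, inverting C8 from R to S and giving the 7,8-cis arrangement.

Step 20
Reactants: 24 (5S,6S,7S,8S)-5-[(tert-butyldimethylsilyl)oxy]-8-{[7-methoxy-4-oxo-2-(2-phenylethyl)-4H-chromen-6-yl]oxy}-6,7-bis(methoxymethoxy)-2-(2-phenylethyl)-5,6,7,8-tetrahydro-4H-chromen-4-one
Product: 25 (5S,6R,7S,8S)-5,6,7-trihydroxy-8-{[7-methoxy-4-oxo-2-(2-phenylethyl)-4H-chromen-6-yl]oxy}-2-(2-phenylethyl)-5,6,7,8-tetrahydro-4H-chromen-4-one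
Conditions: 6 M aq. HCl/THF (1:3), 40 °C
Reagents that add atoms: none
Why: Acid-catalysed acetal hydrolysis (MOM) and desilylation (TBS) free the triol, while protonation of the pyranone carbonyl to a hydroxypyrylium suppresses ionization at C5 and C8, so no stereocentre is touched.

## Compound list

1 | 2-methoxybenzene-1,4-diol | COc1cc(O)ccc1O | starting material
2 | 1-(2,5-dihydroxy-4-methoxyphenyl)ethan-1-one | CC(=O)c1cc(O)c(OC)cc1O | intermediate
3 | 1-[5-(benzyloxy)-2-hydroxy-4-methoxyphenyl]ethan-1-one | CC(=O)c1cc(OCc2ccccc2)c(OC)cc1O | intermediate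
4 | ethyl 3-phenylpropanoate | CCOC(=O)CCc1ccccc1 | starting material
5 | 1-[5-(benzyloxy)-2-hydroxy-4-methoxyphenyl]-5-phenylpentane-1,3-dione | O=C(CCc1ccccc1)CC(=O)c1cc(OCc2ccccc2)c(OC)cc1O | intermediate
6 | 6-(benzyloxy)-7-methoxy-2-(2-phenylethyl)-4H-chromen-4-one | COc1cc2oc(CCc3ccccc3)cc(=O)c2cc1OCc1ccccc1 | intermediate
7 | 6-hydroxy-7-methoxy-2-(2-phenylethyl)-4H-chromen-4-one | COc1cc2oc(CCc3ccccc3)cc(=O)c2cc1O | intermediate
8 | (but-3-yn-1-yl)benzene | C#CCCc1ccccc1 | starting material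
9 | 5-phenylpent-2-ynal | O=CC#CCCc1ccccc1 | intermediate
10 | methyl 4,6-O-[(R)-benzylidene]-α-D-glucopyranoside | CO[C@H]1O[C@@H]2CO[C@@H](c3ccccc3)O[C@H]2[C@H](O)[C@H]1O | starting material
11 | methyl 4,6-O-[(R)-benzylidene]-2-O-(4-methoxybenzyl)-α-D-glucopyranoside | CO[C@H]1O[C@@H]2CO[C@@H](c3ccccc3)O[C@H]2[C@H](O)[C@H]1OCc1ccc(OC)cc1 | intermediate
12 | methyl 2-O-(4-methoxybenzyl)-α-D-glucopyranoside | CO[C@H]1O[C@H](CO)[C@@H](O)[C@H](O)[C@H]1OCc1ccc(OC)cc1 | intermediate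
13 | methyl 6-deoxy-6-iodo-2-O-(4-methoxybenzyl)-α-D-glucopyranoside | CO[C@H]1O[C@H](CI)[C@@H](O)[C@H](O)[C@H]1OCc1ccc(OC)cc1 | intermediate
14 | methyl 6-deoxy-6-iodo-3,4-bis-O-(methoxymethyl)-2-O-(4-methoxybenzyl)-α-D-glucopyranoside | CO[C@H]1O[C@H](CI)[C@@H](OCOC)[C@H](OCOC)[C@H]1OCc1ccc(OC)cc1 | intermediate
15 | methyl 6-deoxy-3,4-bis-O-(methoxymethyl)-2-O-(4-methoxybenzyl)-α-D-xylo-hex-5-enopyranoside | CO[C@H]1OC(=C)[C@@H](OCOC)[C@H](OCOC)[C@H]1OCc1ccc(OC)cc1 | intermediate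
16 | (2S,3R,4S,5S)-5-hydroxy-2,3-bis(methoxymethoxy)-4-[(4-methoxybenzyl)oxy]cyclohexan-1-one (three ether groups mutually trans, 5-OH axial and cis to the 4-OPMB) | O=C1C[C@H](O)[C@H](OCc2ccc(OC)cc2)[C@@H](OCOC)[C@@H]1OCOC | intermediate
17 | (1S,3S,4R,5R,6S)-4,5-bis(methoxymethoxy)-6-[(4-methoxybenzyl)oxy]cyclohexane-1,3-diol (1-OH axial, 3-OH equatorial and trans to the 4-OMOM) | O[C@H]1C[C@H](O)[C@H](OCc2ccc(OC)cc2)[C@@H](OCOC)[C@@H]1OCOC | intermediate
18 | (1S,2S,3R,4S,5S)-5-[(tert-butyldimethylsilyl)oxy]-3,4-bis(methoxymethoxy)-2-[(4-methoxybenzyl)oxy]cyclohexan-1-ol | CC(C)(C)[Si](C)(C)O[C@H]1C[C@H](O)[C@H](OCc2ccc(OC)cc2)[C@@H](OCOC)[C@@H]1OCOC | intermediate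
19 | (2R,3S,4S,5S)-5-[(tert-butyldimethylsilyl)oxy]-3,4-bis(methoxymethoxy)-2-[(4-methoxybenzyl)oxy]cyclohexan-1-one (all four oxygen substituents mutually trans, equatorial) | CC(C)(C)[Si](C)(C)O[C@H]1CC(=O)[C@H](OCc2ccc(OC)cc2)[C@@H](OCOC)[C@@H]1OCOC | intermediate
20 | (3S,4S,5S,6R)-3-[(tert-butyldimethylsilyl)oxy]-2-(1-hydroxy-5-phenylpent-2-yn-1-yl)-4,5-bis(methoxymethoxy)-6-[(4-methoxybenzyl)oxy]cyclohexan-1-one (epimer mixture at C2 and the carbinol carbon, left undefined) | CC(C)(C)[Si](C)(C)O[C@H]1C(C(O)C#CCCc2ccccc2)C(=O)[C@H](OCc2ccc(OC)cc2)[C@@H](OCOC)[C@@H]1OCOC | intermediate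
21 | (3S,4S,5S,6R)-3-[(tert-butyldimethylsilyl)oxy]-4,5-bis(methoxymethoxy)-6-[(4-methoxybenzyl)oxy]-2-(5-phenylpent-2-ynoyl)cyclohexan-1-one (ynedione, largely enolized at C2) | CC(C)(C)[Si](C)(C)O[C@H]1C(C(=O)C#CCCc2ccccc2)C(=O)[C@H](OCc2ccc(OC)cc2)[C@@H](OCOC)[C@@H]1OCOC | intermediate (not isolated)
22 | (5S,6S,7S,8R)-5-[(tert-butyldimethylsilyl)oxy]-6,7-bis(methoxymethoxy)-8-[(4-methoxybenzyl)oxy]-2-(2-phenylethyl)-5,6,7,8-tetrahydro-4H-chromen-4-one (5-, 6-, 7- and 8-oxygens all trans) | COc1ccc(CO[C@H]2c3oc(CCc4ccccc4)cc(=O)c3[C@H](O[Si](C)(C)C(C)(C)C)[C@@H](OCOC)[C@@H]2OCOC)cc1 | intermediate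
23 | (5S,6S,7R,8R)-5-[(tert-butyldimethylsilyl)oxy]-8-hydroxy-6,7-bis(methoxymethoxy)-2-(2-phenylethyl)-5,6,7,8-tetrahydro-4H-chromen-4-one | O[C@H]1c2oc(CCc3ccccc3)cc(=O)c2[C@H](O[Si](C)(C)C(C)(C)C)[C@@H](OCOC)[C@@H]1OCOC | intermediate
24 | (5S,6S,7S,8S)-5-[(tert-butyldimethylsilyl)oxy]-8-{[7-methoxy-4-oxo-2-(2-phenylethyl)-4H-chromen-6-yl]oxy}-6,7-bis(methoxymethoxy)-2-(2-phenylethyl)-5,6,7,8-tetrahydro-4H-chromen-4-one (8-OAr now cis to 7-O) | COc1cc2oc(CCc3ccccc3)cc(=O)c2cc1O[C@@H]1c2oc(CCc3ccccc3)cc(=O)c2[C@H](O[Si](C)(C)C(C)(C)C)[C@@H](OCOC)[C@@H]1OCOC | intermediate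
25 | (5S,6R,7S,8S)-5,6,7-trihydroxy-8-{[7-methoxy-4-oxo-2-(2-phenylethyl)-4H-chromen-6-yl]oxy}-2-(2-phenylethyl)-5,6,7,8-tetrahydro-4H-chromen-4-one (CNP0125425.2) | COc1cc2oc(CCc3ccccc3)cc(=O)c2cc1O[C@@H]1c2oc(CCc3ccccc3)cc(=O)c2[C@H](O)[C@@H](O)[C@@H]1O | target

## Summary

Total step count: 20.
Longest linear sequence: 14 steps (steps 7–20, from 10 to 25). The phenol 7 (steps 1–5) and the ynal 9 (step 6) are convergent branches.

Three steps most likely to fail:

**Step 14 (selective silylation).** The equatorial/axial rate difference may be modest and give bis-silyl or wrongly silylated material. The fallback sets out from 16 and comes back at 18, replacing steps 13 and 14. An Evans–Tishchenko reduction of 16 (PhCHO 4 equiv, SmI2 0.3 equiv, THF, −10 °C) transfers hydride intramolecularly from the hemiacetal on the axial oxygen. It gives (1S,2S,3R,4R,5S)-5-hydroxy-3,4-bis(methoxymethoxy)-2-[(4-methoxybenzyl)oxy]cyclohexyl benzoate F1, in which the axial oxygen is already masked and the new equatorial OH is free. TBSOTf/2,6-lutidine (CH2Cl2, −78 °C) then gives (1S,2S,3R,4S,5S)-5-[(tert-butyldimethylsilyl)oxy]-3,4-bis(methoxymethoxy)-2-[(4-methoxybenzyl)oxy]cyclohexyl benzoate F2. Methanolysis of the benzoate (K2CO3, MeOH, rt) delivers 18.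

**Step 16 (lithium aldol).** The enolate of a β-silyloxy, α'-alkoxy ketone may eliminate or form on the wrong side. The fallback sets out from 19 and comes back at 20. The kinetic enolate is trapped as it forms (LiN(i-Pr)2 with Me3SiCl present, THF, −78 °C) as {[(3S,4S,5S,6R)-3-[(tert-butyldimethylsilyl)oxy]-4,5-bis(methoxymethoxy)-6-[(4-methoxybenzyl)oxy]cyclohex-1-en-1-yl]oxy}trimethylsilane F3. This is isolated and joined to 9 in a Lewis-acid Mukaiyama aldol (BF3·OEt2, CH2Cl2, −78 °C), which never exposes a free basic enolate, giving 20 after aqueous work-up.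

**Step 19 (Mitsunobu etherification).** The secondary alcohol is hindered and may eliminate or fail to react. The fallback sets out from 23 (with 7) and comes back at 24. Tf2O/pyridine (CH2Cl2, −40 °C) converts 23 into (5S,6S,7S,8R)-5-[(tert-butyldimethylsilyl)oxy]-6,7-bis(methoxymethoxy)-4-oxo-2-(2-phenylethyl)-5,6,7,8-tetrahydro-4H-chromen-8-yl trifluoromethanesulfonate F4. The preformed caesium phenoxide of 7 (Cs2CO3, MeCN, −20 → 0 °C) displaces it by SN2 with the same inversion at C8, giving 24.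

## Further compounds

F1 | step 14 | (1S,2S,3R,4R,5S)-5-hydroxy-3,4-bis(methoxymethoxy)-2-[(4-methoxybenzyl)oxy]cyclohexyl benzoate | O[C@H]1C[C@H](OC(=O)c2ccccc2)[C@H](OCc2ccc(OC)cc2)[C@@H](OCOC)[C@@H]1OCOC
F2 | step 14 | (1S,2S,3R,4S,5S)-5-[(tert-butyldimethylsilyl)oxy]-3,4-bis(methoxymethoxy)-2-[(4-methoxybenzyl)oxy]cyclohexyl benzoate | CC(C)(C)[Si](C)(C)O[C@H]1C[C@H](OC(=O)c2ccccc2)[C@H](OCc2ccc(OC)cc2)[C@@H](OCOC)[C@@H]1OCOC
F3 | step 16 | {[(3S,4S,5S,6R)-3-[(tert-butyldimethylsilyl)oxy]-4,5-bis(methoxymethoxy)-6-[(4-methoxybenzyl)oxy]cyclohex-1-en-1-yl]oxy}trimethylsilane | CC(C)(C)[Si](C)(C)O[C@H]1C=C(O[Si](C)(C)C)[C@H](OCc2ccc(OC)cc2)[C@@H](OCOC)[C@@H]1OCOC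
F4 | step 19 | (5S,6S,7S,8R)-5-[(tert-butyldimethylsilyl)oxy]-6,7-bis(methoxymethoxy)-4-oxo-2-(2-phenylethyl)-5,6,7,8-tetrahydro-4H-chromen-8-yl trifluoromethanesulfonate | O=S(=O)(O[C@H]1c2oc(CCc3ccccc3)cc(=O)c2[C@H](O[Si](C)(C)C(C)(C)C)[C@@H](OCOC)[C@@H]1OCOC)C(F)(F)F
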